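## Structural features

The target 27 is an achiral, twofold-symmetric chain of five six-membered carbocycles, A–B–C–D–E, each pair joined by a single methylene, and every ring carries a butanoyl ketone. Rings B, C and D are fully substituted 2,4,6-trihydroxyphenyl ketones; rings A and E are their dearomatised relatives, enolised cyclohexanetriones with a gem-dimethyl quaternary carbon. There is no stereocentre (each quaternary carbon bears two identical methyl groups), so no neighbouring stereocentres have to be related. The polyphenol and enol arrays are sensitive to air and base, and the methylene bridges, flanked by ortho and para oxygens, can fragment by retro-Friedel–Crafts (acid) or retro-Michael (base) pathways and recombine. The real difficulty is therefore sequence control: five nearly identical nucleophilic rings and four identical CH2 links must be joined in one defined order without statistical condensation, and rings B, C and D are hexasubstituted. The key step exploits rings B and D: the carbon bearing the inner methylene (C1) lies between two oxygenated carbons (C2, C6), the third oxygen is para (C4), and C3 and C5 are equivalent until one is acylated. This is exactly the 2-alkyl-1,3,5-trioxygenated benzene that a CH2–C≡C–OSi arm on ring C and a 3-alkoxycyclobutenone assemble.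

## Logic of the disconnections

27 to 23 and two molecules of 25. The two outer methylene–arene bonds, from each outer CH2 to the one unsubstituted carbon of rings B and D, are cut. The end rings are the most sensitive and the cheapest part, 23 has exactly two nucleophilic carbons and 27 has none, so the coupling cannot overshoot on carbon. The pentamer falls to a trimer and a monocyclic unit used twice. The forward step must be directional, so the one-carbon electrophile is placed on the end-ring partner only (25, reacting through 26).

25 to 24 to 3. The C–CH2N bond and then the two C–CH3 bonds at one ring carbon are cut. This returns the end ring to 3, which is also the source of ring C. The forward C-methylation must stop at the gem-dimethyl stage, and the aminomethylation must hit the single free ring carbon of 24.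

23 to 22 to 20. The O-benzyl and O-ethyl bonds are cut first, then the two aryl–acyl bonds on rings B and D. The ketones of B and D are introduced after ring construction because the annulation delivers these rings unacylated. The forward acylation must place one acyl group per ring and leave the bridges intact; a nitrile-based acylation is chosen because the iminium product switches the ring off. Benzyl ethers, not acetals, protect ring C so that no one-carbon electrophile is released while rings B and D still have free carbons.

20 to 19 to 9 and two molecules of 14. After removal of the silyl groups, two bonds are cut in each of rings B and D: bridge-bearing carbon to phenol carbon, and siloxy carbon to the adjacent CH. Rings B and D are thus grown on the arms of ring C, so the inner bridges are never made by electrophilic substitution and their position is fixed. The trimer falls to a monocyclic bis(alkyne) and a four-carbon ring that is used twice. The forward step needs a regioselective ketene–alkyne union and a ring C with no free OH or ketone that could trap ketenes.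

9 to 7. Each C≡C–O unit is cut back to an ester: the oxygen-bearing alkyne carbon is the ester carbonyl carbon and the neighbouring alkyne carbon is a one-carbon insert. The arms become ordinary arylacetates. The forward ynolate chemistry uses strong bases and a carbenoid, which a free aryl ketone would not survive; the ketone of ring C is therefore carried from 6 to 19 as a silyl enol ether that leaves with the other silyl groups.

7 to 6. The two aryl–CH2 bonds are cut to an aryl dibromide and a zinc ester enolate. This avoids a 2,4,6-trialkoxybenzyl halide, a class that ionises and self-alkylates. The forward coupling must work twice at bromides flanked by two benzyloxy groups.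

6 to 5 to 4 to 3 to 1 and 2. The silyl enol ether, the benzyl ethers, the two C–Br bonds and the aryl–acyl bond are removed in turn. Each forward step is a standard operation on a ring whose substitution pattern leaves one outcome only.

14 to 13 to 10 and 11. The two C–Cl bonds are restored and the four-membered ring is cut into a haloketene (from 10) and the ynol ether 11. The forward cycloaddition must place the ethoxy group at C3, which alkyne polarisation ensures.

## Other disconnections considered

Alternative 1: The cut lies inside ring C, at the two ring bonds flanking the carbon between the bridges. That carbon returns to dimethyl carbonate A2 and the other five ring carbons to the open-chain triacylmethane A1.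
- Forward key step: threefold deprotonation of A1, C-acylation of one outer α-methylene by A2, Dieckmann-type closure of the other α-methylene onto the new ester, and enolisation to the aromatic trimer core A3.
- In favour: ring C is made last from acyclic material, so nothing has to be coupled to a hexasubstituted arene; rings B and D enter as intact protected aryl groups; aromatisation drives the closure.
- Against: A1 has three α-methylenes of similar acidity (two arylethyl, one propyl), and acylation at the propyl chain would close a different ring. O-acylation and arrested open-chain products are also likely.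
- Comparison: A3 still lacks the acyl groups of rings B and D and the outer bridges, so the later chapters equal those of the chosen plan. On mechanism, the chosen plan replaces a condensation steered by small acidity differences with a pericyclic cascade steered by alkyne polarisation. On step economy Alternative 1 is probably equal or slightly shorter, and it is better in needing no ynolate chemistry.

Alternative 2: The cut is at the two bonds between ring C and the inner methylenes, with ring C as the dibromide A4 and ring B (identical to D) as the benzylic zinc reagent A5.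
- Forward key step: double sp2–sp3 Negishi coupling under zerovalent palladium catalysis to the protected trimer A6.
- In favour: it is the most convergent option. A5 already carries its butanoyl group, so no acylation is needed after the rings are joined; on this point and on step count it is better than the chosen plan. Zinc reagents tolerate the ketones.
- Against: A5 has to be made by zinc insertion into a benzylic carbon–halogen bond on a 2,4,6-trioxygenated ring, a position prone to ionisation and self-alkylation. The coupling joins a bromide flanked by two alkoxy groups to a benzyl nucleophile flanked by two alkoxy groups, twice on one ring, so slow transmetalation, homocoupling of A5 and protodebromination are to be expected. The nine acetals of A6 must later be cleaved beside free ring carbons, releasing one-carbon electrophiles.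
- Comparison: both plans reach the same BCD core, and A6 is further advanced. The chosen plan also needs a palladium coupling at the same hindered carbons (step 5), but with a small zinc enolate, and it builds rings B and D instead of forcing two hindered arenes together.

Alternative 3: The cut lies inside end rings A and E, with the same two-bond pattern as the chosen key step. It leads back to the trimer bis(siloxyalkyne) A8 and the gem-dimethyl cyclobutenone A7.
- Forward key step: A7 opens to a vinylketene, adds [2+2] to each siloxyalkyne terminus, and the adduct opens and closes by six-electron electrocyclisation. The quaternary carbon blocks tautomerisation, so the rings stay as the dienones of A9.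
- In favour: the mechanism is the same as in the chosen plan, so on that point the two are equal. It installs the quaternary carbons without the unselective C-methylation of step 13 and fixes the outer bridges without any methylene-transfer coupling (step 15); on both points it is better.
- Against: it does not make the BCD core. A8 is itself a fully assembled and protected BCD array carrying two further homologated arms, with three ketones to be masked during ynolate formation, on a large crowded intermediate. A9 lacks the end-ring butanoyl groups, which would require two late C-acylations of enolised triones next to labile bridges.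
- Comparison: it could extend the chosen plan but not replace it, and its linear sequence would be clearly longer.

Key step: step 9

Assumption: the silyl enol ether of ring C (6 to 19) is drawn as the Z isomer expected from amine/silyl triflate enolisation of a di-ortho-substituted aryl ketone; its geometry has no consequence because step 10 returns the ketone.

## Route

Step 1
Reactants: 1 phloroglucinol; 2 butyryl chloride
Product: 3 1-(2,4,6-trihydroxyphenyl)butan-1-one
Conditions: AlCl3, PhNO2–CH2Cl2, 0 → 45 °C; aq. HCl
Reagents that add atoms: none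
Why: Friedel–Crafts acylation of the threefold symmetric triol; the first acyl group deactivates the ring, so a single ketone should enter.

Step 2
Reactants: 3 1-(2,4,6-trihydroxyphenyl)butan-1-one
Product: 4 1-(3,5-dibromo-2,4,6-trihydroxyphenyl)butan-1-one
Conditions: NBS (2.05 equiv), MeCN, 0 °C
Reagents that add atoms: N-bromosuccinimide, O=C1CCC(=O)N1Br
Why: Electrophilic aromatic bromination; the two remaining ring carbons are equivalent and strongly activated, so two equivalents should fill both and leave the side chain alone.

Step 3
Reactants: 4 1-(3,5-dibromo-2,4,6-trihydroxyphenyl)butan-1-one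
Product: 5 1-[2,4,6-tris(benzyloxy)-3,5-dibromophenyl]butan-1-one
Conditions: BnBr, K2CO3, Bu4NI (cat.), DMF, 60 °C
Reagents that add atoms: benzyl bromide, BrCc1ccccc1
Why: Williamson etherification of an acidic triol whose ring carbons are all substituted, so only O-alkylation is possible; benzyl ethers tolerate the bases and heat up to the key step and later leave without releasing a one-carbon electrophile.

Step 4
Reactants: 5 1-[2,4,6-tris(benzyloxy)-3,5-dibromophenyl]butan-1-one
Product: 6 {[(1Z)-1-[2,4,6-tris(benzyloxy)-3,5-dibromophenyl]but-1-en-1-yl]oxy}triisopropylsilane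
Conditions: i-Pr3SiOTf, Et3N, CH2Cl2, 0 → 25 °C
Reagents that add atoms: triisopropylsilyl trifluoromethanesulfonate, CC(C)[Si](OS(=O)(=O)C(F)(F)F)(C(C)C)C(C)C
Why: Soft enolisation (silyl triflate and amine) turns the hindered aryl ketone into its silyl enol ether, the Z isomer avoiding the clash of the ethyl group with the di-ortho-substituted arene; the mask removes the electrophilic and acidic ketone before the ynolate chemistry.

Step 5
Reactants: 6 {[(1Z)-1-[2,4,6-tris(benzyloxy)-3,5-dibromophenyl]but-1-en-1-yl]oxy}triisopropylsilane
Product: 7 diethyl 2,2'-{2,4,6-tris(benzyloxy)-5-[(1Z)-1-(triisopropylsilyloxy)but-1-en-1-yl]-1,3-phenylene}diacetate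
Conditions: BrZnCH2CO2Et (from BrCH2CO2Et, Zn, THF), Pd2(dba)3 (cat.), XPhos (cat.), THF, 65 °C
Reagents that add atoms: ethyl (bromozincio)acetate, CCOC(=O)C[Zn]Br
Why: Palladium-catalysed α-arylation of a zinc ester enolate (Reformatsky–Negishi coupling); the neutral zinc enolate tolerates the silyl enol ether and benzyl ethers, and a bulky biaryl phosphine should carry oxidative addition and reductive elimination at the di-ortho-substituted bromides.

Step 6
Reactants: 7 diethyl 2,2'-{2,4,6-tris(benzyloxy)-5-[(1Z)-1-(triisopropylsilyloxy)but-1-en-1-yl]-1,3-phenylene}diacetate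
Product: 9 2,4,6-tris(benzyloxy)-1-[(1Z)-1-(triisopropylsilyloxy)but-1-en-1-yl]-3,5-bis[3-(triisopropylsilyloxy)prop-2-yn-1-yl]benzene, via bis(lithium ynolate) 8 (not isolated)
Conditions: CH2Br2, lithium 2,2,6,6-tetramethylpiperidide, THF, −78 °C; n-BuLi, −78 → 25 °C; i-Pr3SiCl, 0 → 25 °C
Reagents that add atoms: dibromomethane, BrCBr; chlorotriisopropylsilane, CC(C)[Si](Cl)(C(C)C)C(C)C
Why: Kowalski ester homologation stopped at the ynolate: dibromomethyllithium adds to each ester and, after bromine–lithium exchange, a carbenoid 1,2-shift gives ynolate 8, which the bulky silyl chloride traps on oxygen; ring C carries no ketone or OH at this stage.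

Step 7
Reactants: 10 trichloroacetyl chloride; 11 ethoxyacetylene
Product: 13 4,4-dichloro-3-ethoxycyclobut-2-en-1-one, via dichloroketene 12 (not isolated)
Conditions: activated Zn dust, Et2O–DME, 25 °C
Reagents that add atoms: none
Why: Zinc dechlorination of 10 generates dichloroketene 12, which undergoes ketene–alkyne [2+2] cycloaddition; the nucleophilic terminal carbon of the ynol ether bonds to the ketene carbonyl carbon, placing ethoxy at C3.

Step 8
Reactants: 13 4,4-dichloro-3-ethoxycyclobut-2-en-1-one
Product: 14 3-ethoxycyclobut-2-en-1-one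
Conditions: Zn, AcOH, TMEDA, EtOH, 0 °C
Reagents that add atoms: none
Why: Zinc-mediated reductive dechlorination of an α,α-dichloro ketone under amine-buffered conditions that should spare the strained vinylogous ester.

Step 9
Reactants: 9 2,4,6-tris(benzyloxy)-1-[(1Z)-1-(triisopropylsilyloxy)but-1-en-1-yl]-3,5-bis[3-(triisopropylsilyloxy)prop-2-yn-1-yl]benzene; 14 3-ethoxycyclobut-2-en-1-one (two molecules)
Product: 19 2,4,6-tris(benzyloxy)-3,5-bis{[4-ethoxy-2-hydroxy-6-(triisopropylsilyloxy)phenyl]methyl}-1-[(1Z)-1-(triisopropylsilyloxy)but-1-en-1-yl]benzene, via vinylketene 15 (not isolated), via bis(cyclobutenone) adduct 16 (not isolated), via bis(dienylketene) 17 (not isolated), via bis(cyclohexadienone) 18 (not isolated)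
Conditions: 14 (3 equiv), toluene, 80 → 110 °C, slow addition
Reagents that add atoms: 3-ethoxycyclobut-2-en-1-one (second molecule of 14), CCOC1=CC(=O)C1
Why: Two molecules of 14 are consumed per molecule of 9, one for each arm, and on heating each undergoes four-electron electrocyclic ring opening to vinylketene 15. The ketene C=C of 15 adds [2+2] to each siloxyalkyne arm of 9 to give 16, which opens in a second four-electron step to 17. Each dienylketene of 17 closes by a thermal six-electron electrocyclisation to 18, and tautomerisation gives the phenols of 19; this is how each of rings B and D is closed, from two alkyne carbons and four cyclobutenone carbons, with aromatisation as the driving force. The closest known reaction type is the Danheiser benzannulation of 3-alkoxycyclobutenones with siloxyalkynes to 1,3,5-trioxygenated benzenes. No stereocentre is formed, and the ring CH centres of 16 vanish on ring opening. The step needs regioselective ketene–alkyne union: the siloxy oxygen makes the CH2-bearing alkyne carbon nucleophilic, so it bonds to the ketene carbonyl carbon and the bridge carbon ends between the new C–OH and C–OSi carbons, para to ethoxy. Ring C is hexasubstituted and all its oxygens are capped as benzyl ethers or silyl enol ether, so neither a phenol nor a ketone can intercept the ketenes. The two arms should react independently, and the excess of 14 added slowly compensates for ketene dimerisation.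

Step 10
Reactants: 19 2,4,6-tris(benzyloxy)-3,5-bis{[4-ethoxy-2-hydroxy-6-(triisopropylsilyloxy)phenyl]methyl}-1-[(1Z)-1-(triisopropylsilyloxy)but-1-en-1-yl]benzene
Product: 20 1-{2,4,6-tris(benzyloxy)-3,5-bis[(4-ethoxy-2,6-dihydroxyphenyl)methyl]phenyl}butan-1-one
Conditions: Bu4NF, AcOH, THF, 0 → 25 °C
Reagents that add atoms: none
Why: Fluoride cleaves the two aryl silyl ethers and the silyl enol ether, and acetic acid protonates the phenoxides and the enolate, returning the ring C ketone; benzyl and ethyl ethers are untouched and the two free carbons of each new ring become equivalent.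

Step 11
Reactants: 20 1-{2,4,6-tris(benzyloxy)-3,5-bis[(4-ethoxy-2,6-dihydroxyphenyl)methyl]phenyl}butan-1-one
Product: 22 1-{2,4,6-tris(benzyloxy)-3,5-bis[(3-butanoyl-4-ethoxy-2,6-dihydroxyphenyl)methyl]phenyl}butan-1-one, via bis(ketiminium chloride) 21 (not isolated)
Conditions: n-PrCN, ZnCl2 (0.5 equiv), HCl (g), Et2O, 0 °C; then H2O, 90 °C
Reagents that add atoms: butyronitrile, CCCC#N; water, O
Why: Houben–Hoesch acylation: the nitrilium species attacks a free carbon of each 5-ethoxyresorcinol ring, the ketiminium salt 21 deactivates that ring so only one acyl group enters, either free carbon gives the same product, and ring C has no free carbon; hydrolysis gives the ketones.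

Step 12
Reactants: 22 1-{2,4,6-tris(benzyloxy)-3,5-bis[(3-butanoyl-4-ethoxy-2,6-dihydroxyphenyl)methyl]phenyl}butan-1-one
Product: 23 1-{3,5-bis[(3-butanoyl-2,4,6-trihydroxyphenyl)methyl]-2,4,6-trihydroxyphenyl}butan-1-one
Conditions: BCl3, C6HMe5, CH2Cl2, −78 → 0 °C; then H2O
Reagents that add atoms: none
Why: BCl3 cleaves the benzyl ethers at low temperature while pentamethylbenzene captures the benzyl cations, and on warming it removes the two ethyl ethers chelated to the new ortho ketones; the bridges now lie between acyl-deactivated rings and should survive.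

Step 13
Reactants: 3 1-(2,4,6-trihydroxyphenyl)butan-1-one
Product: 24 2-butanoyl-3,5-dihydroxy-4,4-dimethylcyclohexa-2,5-dien-1-one
Conditions: MeI (2.2 equiv), NaOMe, MeOH, 0 → 25 °C
Reagents that add atoms: iodomethane, CI
Why: Dearomative C-methylation of an acylphloroglucinol anion; the carbon methylated first is methylated again to give the gem-dimethyl enolised trione, and limiting the methyl iodide restrains further methylation, the product being separated from under- and over-methylated material.

Step 14
Reactants: 24 2-butanoyl-3,5-dihydroxy-4,4-dimethylcyclohexa-2,5-dien-1-one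
Product: 25 2-butanoyl-6-[(dimethylamino)methyl]-3,5-dihydroxy-4,4-dimethylcyclohexa-2,5-dien-1-one
Conditions: CH2(NMe2)2, CH2Cl2, 0 → 25 °C
Reagents that add atoms: N,N,N',N'-tetramethylmethanediamine, CN(C)CN(C)C
Why: Mannich aminomethylation: the acidic enol protonates the aminal, and the iminium ion released is captured at the only free ring carbon; the product is stored as its internal salt.

Step 15
Reactants: 23 1-{3,5-bis[(3-butanoyl-2,4,6-trihydroxyphenyl)methyl]-2,4,6-trihydroxyphenyl}butan-1-one; 25 2-butanoyl-6-[(dimethylamino)methyl]-3,5-dihydroxy-4,4-dimethylcyclohexa-2,5-dien-1-one (two molecules)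
Product: 27 target pentamer CNP0188003.0 (rings A to E joined by four methylenes), via enone methide 26 (not isolated)
Conditions: 25 (2.4 equiv), 1,4-dioxane, 80 °C, N2 stream; dil. HCl work-up
Reagents that add atoms: 2-butanoyl-6-[(dimethylamino)methyl]-3,5-dihydroxy-4,4-dimethylcyclohexa-2,5-dien-1-one (second molecule of 25), CCCC(=O)C1=C(O)C(C)(C)C(O)=C(CN(C)C)C1=O
Why: Two molecules of 25 are consumed per molecule of 23; thermal loss of dimethylamine from each Mannich base gives the doubly activated Michael acceptor 26, and conjugate addition of the single free carbon of rings B and D followed by enolisation forms both outer bridges; 23 has exactly two free ring carbons and 27 none, so C-alkylation cannot go further.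

## Compound list

1 | phloroglucinol | Oc1cc(O)cc(O)c1 | starting material
2 | butyryl chloride | CCCC(=O)Cl | starting material
3 | 1-(2,4,6-trihydroxyphenyl)butan-1-one | CCCC(=O)c1c(O)cc(O)cc1O | intermediate
4 | 1-(3,5-dibromo-2,4,6-trihydroxyphenyl)butan-1-one | CCCC(=O)c1c(O)c(Br)c(O)c(Br)c1O | intermediate
5 | 1-[2,4,6-tris(benzyloxy)-3,5-dibromophenyl]butan-1-one | CCCC(=O)c1c(OCc2ccccc2)c(Br)c(OCc2ccccc2)c(Br)c1OCc1ccccc1 | intermediate
6 | {[(1Z)-1-[2,4,6-tris(benzyloxy)-3,5-dibromophenyl]but-1-en-1-yl]oxy}triisopropylsilane | CC/C=C(\O[Si](C(C)C)(C(C)C)C(C)C)c1c(OCc2ccccc2)c(Br)c(OCc2ccccc2)c(Br)c1OCc1ccccc1 | intermediate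
7 | diethyl 2,2'-{2,4,6-tris(benzyloxy)-5-[(1Z)-1-(triisopropylsilyloxy)but-1-en-1-yl]-1,3-phenylene}diacetate | CC/C=C(\O[Si](C(C)C)(C(C)C)C(C)C)c1c(OCc2ccccc2)c(CC(=O)OCC)c(OCc2ccccc2)c(CC(=O)OCC)c1OCc1ccccc1 | intermediate
8 | bis(lithium ynolate) of ring C (two CH2–C≡C–OLi arms) | CC/C=C(\O[Si](C(C)C)(C(C)C)C(C)C)c1c(OCc2ccccc2)c(CC#CO[Li])c(OCc2ccccc2)c(CC#CO[Li])c1OCc1ccccc1 | intermediate
9 | 2,4,6-tris(benzyloxy)-1-[(1Z)-1-(triisopropylsilyloxy)but-1-en-1-yl]-3,5-bis[3-(triisopropylsilyloxy)prop-2-yn-1-yl]benzene | CC/C=C(\O[Si](C(C)C)(C(C)C)C(C)C)c1c(OCc2ccccc2)c(CC#CO[Si](C(C)C)(C(C)C)C(C)C)c(OCc2ccccc2)c(CC#CO[Si](C(C)C)(C(C)C)C(C)C)c1OCc1ccccc1 | intermediate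
10 | trichloroacetyl chloride | ClC(=O)C(Cl)(Cl)Cl | starting material
11 | ethoxyacetylene | CCOC#C | starting material
12 | dichloroketene | ClC(Cl)=C=O | intermediate
13 | 4,4-dichloro-3-ethoxycyclobut-2-en-1-one | CCOC1=CC(=O)C1(Cl)Cl | intermediate
14 | 3-ethoxycyclobut-2-en-1-one | CCOC1=CC(=O)C1 | intermediate
15 | 3-ethoxybuta-1,3-dien-1-one (vinylketene) | C=C(OCC)C=C=O | intermediate
16 | bis(cyclobutenone) adduct: each arm CH2 on C2 of a 4-(1-ethoxyethenyl)-3-(triisopropylsilyloxy)cyclobut-2-en-1-one; ring CH centres undefined (mixture, lost on ring opening) | CC/C=C(\O[Si](C(C)C)(C(C)C)C(C)C)c1c(OCc2ccccc2)c(CC2=C(O[Si](C(C)C)(C(C)C)C(C)C)C(C(OCC)=C)C2=O)c(OCc2ccccc2)c(CC2=C(O[Si](C(C)C)(C(C)C)C(C)C)C(C(OCC)=C)C2=O)c1OCc1ccccc1 | intermediate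
17 | bis(dienylketene): each arm CH2–C(=C=O)–C(OSi)=CH–C(OEt)=CH2, drawn in the geometry that can close | CC/C=C(\O[Si](C(C)C)(C(C)C)C(C)C)c1c(OCc2ccccc2)c(CC(=C=O)/C(O[Si](C(C)C)(C(C)C)C(C)C)=C\C(OCC)=C)c(OCc2ccccc2)c(CC(=C=O)/C(O[Si](C(C)C)(C(C)C)C(C)C)=C\C(OCC)=C)c1OCc1ccccc1 | intermediate
18 | bis(cyclohexa-2,4-dienone): each arm CH2 on C2 of a 5-ethoxy-3-(triisopropylsilyloxy)cyclohexa-2,4-dien-1-one | CC/C=C(\O[Si](C(C)C)(C(C)C)C(C)C)c1c(OCc2ccccc2)c(CC2=C(O[Si](C(C)C)(C(C)C)C(C)C)C=C(OCC)CC2=O)c(OCc2ccccc2)c(CC2=C(O[Si](C(C)C)(C(C)C)C(C)C)C=C(OCC)CC2=O)c1OCc1ccccc1 | intermediate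
19 | 2,4,6-tris(benzyloxy)-3,5-bis{[4-ethoxy-2-hydroxy-6-(triisopropylsilyloxy)phenyl]methyl}-1-[(1Z)-1-(triisopropylsilyloxy)but-1-en-1-yl]benzene | CC/C=C(\O[Si](C(C)C)(C(C)C)C(C)C)c1c(OCc2ccccc2)c(Cc2c(O)cc(OCC)cc2O[Si](C(C)C)(C(C)C)C(C)C)c(OCc2ccccc2)c(Cc2c(O)cc(OCC)cc2O[Si](C(C)C)(C(C)C)C(C)C)c1OCc1ccccc1 | intermediate
20 | 1-{2,4,6-tris(benzyloxy)-3,5-bis[(4-ethoxy-2,6-dihydroxyphenyl)methyl]phenyl}butan-1-one | CCCC(=O)c1c(OCc2ccccc2)c(Cc2c(O)cc(OCC)cc2O)c(OCc2ccccc2)c(Cc2c(O)cc(OCC)cc2O)c1OCc1ccccc1 | intermediate
21 | bis(ketiminium chloride) of 22 (C=NH2+ in place of each new C=O) | CCCC(=O)c1c(OCc2ccccc2)c(Cc2c(O)c(C(=[NH2+])CCC)c(OCC)cc2O)c(OCc2ccccc2)c(Cc2c(O)c(C(=[NH2+])CCC)c(OCC)cc2O)c1OCc1ccccc1.[Cl-].[Cl-] | intermediate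
22 | 1-{2,4,6-tris(benzyloxy)-3,5-bis[(3-butanoyl-4-ethoxy-2,6-dihydroxyphenyl)methyl]phenyl}butan-1-one | CCCC(=O)c1c(OCc2ccccc2)c(Cc2c(O)c(C(=O)CCC)c(OCC)cc2O)c(OCc2ccccc2)c(Cc2c(O)c(C(=O)CCC)c(OCC)cc2O)c1OCc1ccccc1 | intermediate
23 | 1-{3,5-bis[(3-butanoyl-2,4,6-trihydroxyphenyl)methyl]-2,4,6-trihydroxyphenyl}butan-1-one (BCD trimer) | CCCC(=O)c1c(O)c(Cc2c(O)c(C(=O)CCC)c(O)cc2O)c(O)c(Cc2c(O)c(C(=O)CCC)c(O)cc2O)c1O | intermediate
24 | 2-butanoyl-3,5-dihydroxy-4,4-dimethylcyclohexa-2,5-dien-1-one | CCCC(=O)C1=C(O)C(C)(C)C(O)=CC1=O | intermediate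
25 | 2-butanoyl-6-[(dimethylamino)methyl]-3,5-dihydroxy-4,4-dimethylcyclohexa-2,5-dien-1-one | CCCC(=O)C1=C(O)C(C)(C)C(O)=C(CN(C)C)C1=O | intermediate
26 | 2-butanoyl-3-hydroxy-4,4-dimethyl-6-methylidenecyclohex-2-ene-1,5-dione (enone methide) | CCCC(=O)C1=C(O)C(C)(C)C(=O)C(=C)C1=O | intermediate
27 | CNP0188003.0: ring C (3,5-bridged 2,4,6-trihydroxyphenyl propyl ketone) joined by CH2 to rings B and D (butanoylphloroglucinols), each joined by CH2 to an end ring A or E (2-butanoyl-3,5-dihydroxy-4,4-dimethylcyclohexa-2,5-dien-1-one unit); no stereocentre | CCCC(=O)C1=C(O)C(C)(C)C(O)=C(Cc2c(O)c(Cc3c(O)c(Cc4c(O)c(CC5=C(O)C(C)(C)C(O)=C(C(=O)CCC)C5=O)c(O)c(C(=O)CCC)c4O)c(O)c(C(=O)CCC)c3O)c(O)c(C(=O)CCC)c2O)C1=O | target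

## Step count and least certain steps

Total: 15 steps. Longest linear sequence: 11 steps (1, 2, 3, 4, 5, 6, 9, 10, 11, 12, 15).

Step 9 (key step). The vinylketene may be lost to dimerisation or to O-acylation of the phenols as they form. The second annulation may stall next to the crowded ring C, and the siloxyalkyne arms may undergo thermal silyl migration to silylketenes before they are intercepted. Fallback: the inner bridges are made by quinone-methide alkylation instead. Setting out from 3, double aminomethylation with CH2(NMe2)2 gives 1-{3,5-bis[(dimethylamino)methyl]-2,4,6-trihydroxyphenyl}butan-1-one F1. Heating F1 with a large excess of 3 in dioxane alkylates one free carbon of each of two molecules of 3, and the route is rejoined at 23.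

Step 5. Oxidative addition and transmetalation at bromides flanked by two benzyloxy groups may be slow, so that coupling stops after one arm or protodebromination takes over. Fallback: the arms are built through aryllithium chemistry. Setting out from 6, double bromine–lithium exchange (t-BuLi, THF, −78 °C) and trapping with diethyl oxalate gives diethyl 2,2'-{2,4,6-tris(benzyloxy)-5-[(1Z)-1-(triisopropylsilyloxy)but-1-en-1-yl]-1,3-phenylene}bis(2-oxoacetate) F2. Reduction with SmI2, HMPA and t-BuOH takes each keto ester through the carbinol to the deoxygenated ester, and the route is rejoined at 7.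

Step 6. The lithium amide or the carbenoid may deprotonate the arylacetate α-methylene instead of adding to the ester carbonyl, the ynolate may be silylated on carbon, and excess alkyllithium may attack the benzylic ether positions on warming. Fallback: the ynolate is made by acetylide oxidation. Setting out from 7, i-Bu2AlH at −78 °C gives 2,2'-{2,4,6-tris(benzyloxy)-5-[(1Z)-1-(triisopropylsilyloxy)but-1-en-1-yl]-1,3-phenylene}diacetaldehyde F3. Ohira–Bestmann homologation (dimethyl (1-diazo-2-oxopropyl)phosphonate, K2CO3, MeOH) gives 2,4,6-tris(benzyloxy)-1,3-di(prop-2-yn-1-yl)-5-[(1Z)-1-(triisopropylsilyloxy)but-1-en-1-yl]benzene F4. Deprotonation with LiN(SiMe3)2, oxidation of the acetylides with LiOOt-Bu to ynolate 8 and O-silylation with i-Pr3SiOTf rejoin the route at 9.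

Step 11. Under HCl and ZnCl2 the still unacylated, electron-rich rings B and D may be protonated at the bridge carbon, leading to retro-Friedel–Crafts scission and scrambling of the inner bridges; partial loss of benzyl groups is also possible. Fallback: the acyl group is built in two stages under milder electrophilic conditions. Setting out from 20, Vilsmeier–Haack formylation (POCl3, DMF, 0 °C; aq. NaOAc) gives 1-{2,4,6-tris(benzyloxy)-3,5-bis[(4-ethoxy-3-formyl-2,6-dihydroxyphenyl)methyl]phenyl}butan-1-one F5. Excess n-PrMgBr at −78 → 0 °C gives 1-{2,4,6-tris(benzyloxy)-3,5-bis{[4-ethoxy-2,6-dihydroxy-3-(1-hydroxybutyl)phenyl]methyl}phenyl}butan-1-one F6 as a mixture of diastereomers; the hindered ring C ketone should only be enolised. Oxidation with MnO2 rejoins the route at 22.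

Step 15. Retro-Mannich and retro-Michael processes may scramble methylene bridges between rings, and the end-ring unit may condense with itself after loss of its aminomethyl group. Fallback: the polarity is reversed. Setting out from 23, CH2(NMe2)2 gives 1-{3,5-bis({3-butanoyl-5-[(dimethylamino)methyl]-2,4,6-trihydroxyphenyl}methyl)-2,4,6-trihydroxyphenyl}butan-1-one F7, which has no free ring carbon left. Heating F7 with an excess of 24 in dioxane traps each quinone methide with the end-ring nucleophile, and the route is rejoined at 27.

## Further compounds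

F1 | step 9 | 1-{3,5-bis[(dimethylamino)methyl]-2,4,6-trihydroxyphenyl}butan-1-one | CCCC(=O)c1c(O)c(CN(C)C)c(O)c(CN(C)C)c1O
F2 | step 5 | diethyl 2,2'-{2,4,6-tris(benzyloxy)-5-[(1Z)-1-(triisopropylsilyloxy)but-1-en-1-yl]-1,3-phenylene}bis(2-oxoacetate) | CC/C=C(\O[Si](C(C)C)(C(C)C)C(C)C)c1c(OCc2ccccc2)c(C(=O)C(=O)OCC)c(OCc2ccccc2)c(C(=O)C(=O)OCC)c1OCc1ccccc1
F3 | step 6 | 2,2'-{2,4,6-tris(benzyloxy)-5-[(1Z)-1-(triisopropylsilyloxy)but-1-en-1-yl]-1,3-phenylene}diacetaldehyde | CC/C=C(\O[Si](C(C)C)(C(C)C)C(C)C)c1c(OCc2ccccc2)c(CC=O)c(OCc2ccccc2)c(CC=O)c1OCc1ccccc1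
F4 | step 6 | 2,4,6-tris(benzyloxy)-1,3-di(prop-2-yn-1-yl)-5-[(1Z)-1-(triisopropylsilyloxy)but-1-en-1-yl]benzene | CC/C=C(\O[Si](C(C)C)(C(C)C)C(C)C)c1c(OCc2ccccc2)c(CC#C)c(OCc2ccccc2)c(CC#C)c1OCc1ccccc1
F5 | step 11 | 1-{2,4,6-tris(benzyloxy)-3,5-bis[(4-ethoxy-3-formyl-2,6-dihydroxyphenyl)methyl]phenyl}butan-1-one | CCCC(=O)c1c(OCc2ccccc2)c(Cc2c(O)c(C=O)c(OCC)cc2O)c(OCc2ccccc2)c(Cc2c(O)c(C=O)c(OCC)cc2O)c1OCc1ccccc1
F6 | step 11 | 1-{2,4,6-tris(benzyloxy)-3,5-bis{[4-ethoxy-2,6-dihydroxy-3-(1-hydroxybutyl)phenyl]methyl}phenyl}butan-1-one (carbinol centres undefined, mixture) | CCCC(=O)c1c(OCc2ccccc2)c(Cc2c(O)c(C(O)CCC)c(OCC)cc2O)c(OCc2ccccc2)c(Cc2c(O)c(C(O)CCC)c(OCC)cc2O)c1OCc1ccccc1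
F7 | step 15 | 1-{3,5-bis({3-butanoyl-5-[(dimethylamino)methyl]-2,4,6-trihydroxyphenyl}methyl)-2,4,6-trihydroxyphenyl}butan-1-one | CCCC(=O)c1c(O)c(Cc2c(O)c(C(=O)CCC)c(O)c(CN(C)C)c2O)c(O)c(Cc2c(O)c(C(=O)CCC)c(O)c(CN(C)C)c2O)c1O
A1 | alternative 1 | 4-butanoyl-1,7-bis[2,4,6-tris(methoxymethoxy)phenyl]heptane-3,5-dione | CCCC(=O)C(C(=O)CCc1c(OCOC)cc(OCOC)cc1OCOC)C(=O)CCc1c(OCOC)cc(OCOC)cc1OCOC
A2 | alternative 1 | dimethyl carbonate | COC(=O)OC
A3 | alternative 1 | 1-{2,4,6-trihydroxy-3,5-bis{[2,4,6-tris(methoxymethoxy)phenyl]methyl}phenyl}butan-1-one | CCCC(=O)c1c(O)c(Cc2c(OCOC)cc(OCOC)cc2OCOC)c(O)c(Cc2c(OCOC)cc(OCOC)cc2OCOC)c1O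
A4 | alternative 2 | 1-[3,5-dibromo-2,4,6-tris(methoxymethoxy)phenyl]butan-1-one | CCCC(=O)c1c(OCOC)c(Br)c(OCOC)c(Br)c1OCOC
A5 | alternative 2 | {[3-butanoyl-2,4,6-tris(methoxymethoxy)phenyl]methyl}zinc bromide | CCCC(=O)c1c(OCOC)cc(OCOC)c(C[Zn]Br)c1OCOC
A6 | alternative 2 | 1-{3,5-bis{[3-butanoyl-2,4,6-tris(methoxymethoxy)phenyl]methyl}-2,4,6-tris(methoxymethoxy)phenyl}butan-1-one | CCCC(=O)c1c(OCOC)cc(OCOC)c(Cc2c(OCOC)c(Cc3c(OCOC)cc(OCOC)c(C(=O)CCC)c3OCOC)c(OCOC)c(C(=O)CCC)c2OCOC)c1OCOC
A7 | alternative 3 | 3-ethoxy-4,4-dimethylcyclobut-2-en-1-one | CCOC1=CC(=O)C1(C)C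
A8 | alternative 3 | BCD trimer nonakis(methoxymethyl) ether with a 3-(triisopropylsilyloxy)prop-2-yn-1-yl arm on rings B and D | CCCC(=O)c1c(OCOC)c(CC#CO[Si](C(C)C)(C(C)C)C(C)C)c(OCOC)c(Cc2c(OCOC)c(Cc3c(OCOC)c(CC#CO[Si](C(C)C)(C(C)C)C(C)C)c(OCOC)c(C(=O)CCC)c3OCOC)c(OCOC)c(C(=O)CCC)c2OCOC)c1OCOC
A9 | alternative 3 | protected pentamer with rings A and E as 5-ethoxy-6,6-dimethyl-3-(triisopropylsilyloxy)cyclohexa-2,4-dien-1-ones | CCOC1=CC(O[Si](C(C)C)(C(C)C)C(C)C)=C(Cc2c(OCOC)c(Cc3c(OCOC)c(Cc4c(OCOC)c(CC5=C(O[Si](C(C)C)(C(C)C)C(C)C)C=C(OCC)C(C)(C)C5=O)c(OCOC)c(C(=O)CCC)c4OCOC)c(OCOC)c(C(=O)CCC)c3OCOC)c(OCOC)c(C(=O)CCC)c2OCOC)C(=O)C1(C)C
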